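The seven-membered ring (C4–C5–C6–C7–C8–C9–C10) holds a C5–C6(CH3)2 unit wedged between C4 and the oxygen-bearing C7. This is the imprint of dimethylketene inserted into the C4–C7 bond of a cyclopentanone. In the key step dimethylketene adds [2+2] to silyl enol ether 4 (C7(OTMS)=C4), a cyclopentene that already carries the C9 oxygen and the C10 quaternary centre, and so makes C4–C5 and C6–C7 at once. Desilylation then breaks the temporary C4–C7 bond by retro-aldol and enlarges the five-membered ring to the seven-membered one. An ynone Michael closure adds the cyclohexenone, C11 enolate displacement at C5 closes the cyclobutane, and the two esters come last.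

Key step: step 3

Remark: atom numbers are those of the longipinane skeleton. C1 is the ketone carbon, C2=C3 the alkene (methyl on C3), and C4 and C11 the bridgeheads. C5 is the cyclobutane CH bonded to C6, and C6 the gem-dimethyl carbon. C7 is the tiglate carbon, C8 the methylene, C9 the senecioate carbon, and C10 the methyl-bearing quaternary carbon.

Step 1
Reactants: 1 (R)-4-(tert-butyldimethylsilyloxy)cyclopent-2-en-1-one
Product: 3 (R)-3-allyl-4-(tert-butyldimethylsilyloxy)cyclopent-2-en-1-one, via lithium enolate 2 (not isolated)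
Conditions: (CH2=CHCH2)2CuLi, THF, −78 °C; then PhS(Cl)=N-t-Bu, −78 °C to rt
Reagents that add atoms: lithium diallylcuprate [Li+].C=CC[Cu-]CC=C
Why: Cuprate 1,4-addition (anti to OTBS) gives the regiodefined enolate 2, which the sulfinimidoyl chloride dehydrogenates in the same flask (Mukaiyama dehydrogenation), so the net result is β-allylation of the enone with C9 untouched and no new stereocentre left.

Step 2
Reactants: 3 (R)-3-allyl-4-(tert-butyldimethylsilyloxy)cyclopent-2-en-1-one
Product: 4 (3S,4R)-3-allyl-4-(tert-butyldimethylsilyloxy)-3-methyl-1-(trimethylsilyloxy)cyclopent-1-ene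
Conditions: Me2CuLi, TMSCl, THF, −78 °C; Et3N, cold aq NaHCO3 work-up
Reagents that add atoms: lithium dimethylcuprate [Li+].C[Cu-]C; chlorotrimethylsilane C[Si](C)(C)Cl
Why: The TMSCl-accelerated Gilman conjugate addition delivers methyl to C10 anti to the neighbouring C9 silyloxy group, which sets the quaternary centre with the allyl arm (future C11–C1) cis to the C9 oxygen, and the enolate is trapped regiospecifically as the C7=C4 silyl enol ether.

Step 3
Reactants: 4 (3S,4R)-3-allyl-4-(tert-butyldimethylsilyloxy)-3-methyl-1-(trimethylsilyloxy)cyclopent-1-ene; 5 isobutyryl chloride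
Product: 8 (5S,6R)-5-allyl-6-hydroxy-2,2,5-trimethylcycloheptane-1,3-dione, via dimethylketene 6 (not isolated), via siloxycyclobutanone 7 (not isolated)
Conditions: 5 (slow addition), Et3N, toluene, 80 °C; then 48% aq HF, MeCN, 0 °C to rt
Reagents that add atoms: none
Why: Et3N dehydrochlorinates 5 to dimethylketene 6, whose electrophilic central carbon (future C5) is attacked by the nucleophilic β-carbon C4 of the silyl enol ether while the developing enolate carbon (future C6) closes on the silyloxocarbenium carbon C7, an asynchronous thermal ketene–enol ether [2+2] cycloaddition that gives 3-siloxycyclobutanone 7. The closest known reaction type is the ketene/silyl enol ether cycloaddition–ring-opening sequence that turns 1-siloxycyclopentenes into cycloheptane-1,3-diones. The four-membered ring C4–C5–C6–C7 forms by cycloaddition, cis-fused on the cyclopentene face opposite to the allyl and OTBS groups, and HF then frees the C7 oxygen so that strain-driven retro-aldol scission of C4–C7 converts the bicyclo[3.2.0]heptanone into the seven-membered 1,3-dione (the same HF cleaves the C9 silyl ether, which must be free in step 4). The two stereocentres made in 7 (C4, C7) are erased in the ring enlargement, so facial selectivity is immaterial, and C9 and C10 are untouched. The step needs regioselectivity (C5 to C4, C6 to C7) and chemoselectivity over the allyl group: the first is fixed by the polarity of the enol ether, whose position was set in step 2, and the second by the inertness of an unactivated terminal alkene towards dimethylketene.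

Step 4
Reactants: 8 (5S,6R)-5-allyl-6-hydroxy-2,2,5-trimethylcycloheptane-1,3-dione
Product: 9 (3R,5R,6S)-6-allyl-3,5-dihydroxy-2,2,6-trimethylcycloheptan-1-one
Conditions: Me4NBH(OAc)3, MeCN–AcOH, −30 °C
Reagents that add atoms: none
Why: In this Evans–Saksena reduction the free C9 hydroxyl binds the triacetoxyborohydride and hands hydride to the C7 carbonyl from its own face, which gives the 1,3-anti (7R) alcohol and leaves the undirected, more hindered C5 ketone alone.

Step 5
Reactants: 9 (3R,5R,6S)-6-allyl-3,5-dihydroxy-2,2,6-trimethylcycloheptan-1-one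
Product: 10 (3R,5R,6S)-6-allyl-3,5-bis(tert-butyldimethylsilyloxy)-2,2,6-trimethylcycloheptan-1-one
Conditions: TBSOTf, 2,6-lutidine, CH2Cl2, 0 °C to rt
Reagents that add atoms: tert-butyldimethylsilyl triflate CC(C)(C)[Si](C)(C)OS(=O)(=O)C(F)(F)F
Why: Silyl triflate silylation copes with both neopentyl-type secondary alcohols and removes the retro-aldol liability (C7–O next to the C5 ketone) before the basic steps.

Step 6
Reactants: 10 (3R,5R,6S)-6-allyl-3,5-bis(tert-butyldimethylsilyloxy)-2,2,6-trimethylcycloheptan-1-one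
Product: 11 2-[(1S,2R,4R)-2,4-bis(tert-butyldimethylsilyloxy)-1,5,5-trimethyl-6-oxocycloheptyl]acetaldehyde
Conditions: O3, CH2Cl2, −78 °C; PPh3
Reagents that add atoms: ozone [O-][O+]=O
Why: Ozonolysis with reductive work-up cleaves the only alkene of 10 and shortens the allyl arm to the C11–C1 acetaldehyde unit.

Step 7
Reactants: 11 2-[(1S,2R,4R)-2,4-bis(tert-butyldimethylsilyloxy)-1,5,5-trimethyl-6-oxocycloheptyl]acetaldehyde
Product: 12 propargylic alcohol, (3R,5R,6S)-3,5-bis(tert-butyldimethylsilyloxy)-6-(2-hydroxypent-3-ynyl)-2,2,6-trimethylcycloheptan-1-one (carbinol epimers)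
Conditions: MeC≡CMgBr, THF, −78 °C; then H2O
Reagents that add atoms: 1-propynylmagnesium bromide CC#C[Mg]Br
Why: Grignard 1,2-addition is chemoselective for the aldehyde over the C5 ketone, which is shielded by quaternary C6 and the neopentyl C4 methylene, and the new carbinol centre is removed in step 8.

Step 8
Reactants: 12 propargylic alcohol
Product: 13 ynone, (3R,5R,6S)-3,5-bis(tert-butyldimethylsilyloxy)-2,2,6-trimethyl-6-(2-oxopent-3-ynyl)cycloheptan-1-one
Conditions: Dess–Martin periodinane, CH2Cl2, rt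
Reagents that add atoms: none
Why: Dess–Martin oxidation of the propargylic alcohol gives the ynone under near-neutral conditions that spare the silyl ethers.

Step 9
Reactants: 13 ynone
Product: 14 cis-fused bicyclic enedione, 7,9-bis(tert-butyldimethylsilyloxy)-5,11-secolongipin-2-ene-1,5-dione (cyclohexenone C1–C4/C10/C11 fused at C4–C10 to the cycloheptanone; C4–H cis to C10–CH3)
Conditions: t-BuOK (1.1 equiv), THF, −20 °C; then AcOH
Reagents that add atoms: none
Why: Intramolecular Michael addition (6-endo-dig) of the C4 enolate of the C5 ketone to the ynone β-carbon C3 forms the cyclohexenone and is driven by the stabilised vinylogous 1,3-dicarbonyl enolate, and on protonation the epimerisable C4 should settle cis-fused because allylic 1,2-strain with the C3 methyl forces the C5 acyl branch pseudo-axial.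

Step 10
Reactants: 14 cis-fused bicyclic enedione
Product: 15 1-hydroxy-5-ketone, 7,9-bis(tert-butyldimethylsilyloxy)-1-hydroxy-5,11-secolongipin-2-en-5-one (C1 epimers)
Conditions: NaBH4, CeCl3·7H2O, MeOH, −78 °C
Reagents that add atoms: none
Why: Luche 1,2-reduction masks the enone as its allylic alcohol while the C5 ketone, flanked by quaternary C6 and tertiary C4, should not react at this temperature, and the C1 centre is removed again in step 12.

Step 11
Reactants: 15 1-hydroxy-5-ketone
Product: 16 (5S)-1,5-diol, 7,9-bis(tert-butyldimethylsilyloxy)-5,11-secolongipin-2-ene-1,5-diol (C5–OH cis to C4–H and to the C7 oxygen; C1 epimers)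
Conditions: SmI2, H2O, Et3N, THF, rt
Reagents that add atoms: none
Why: The SmI2–water–amine ketone reduction runs through a ketyl and an organosamarium that pyramidalise freely, so, as in dissolving-metal reductions, the more stable alcohol should result, with oxygen on the open outer side of C5 and hydrogen over the six-membered ring, whereas hydride reagents would attack from that outer side.

Step 12
Reactants: 16 (5S)-1,5-diol
Product: 17 (5S)-5-hydroxy enone, 7,9-bis(tert-butyldimethylsilyloxy)-5-hydroxy-5,11-secolongipin-2-en-1-one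
Conditions: MnO2, CH2Cl2, rt
Reagents that add atoms: none
Why: MnO2 oxidises only the allylic C1 alcohol and restores the enone beside the saturated, hindered C5 alcohol.

Step 13
Reactants: 17 (5S)-5-hydroxy enone
Product: 18 (5S)-5-mesylate of 17
Conditions: MsCl, Et3N, CH2Cl2, −20 °C
Reagents that add atoms: methanesulfonyl chloride CS(=O)(=O)Cl
Why: Mesylation through sulfene is little affected by hindrance at the neopentyl C5 alcohol and keeps its configuration.

Step 14
Reactants: 18 (5S)-5-mesylate
Product: 19 (4R,5S,7R,9R,10R,11R)-7,9-bis(tert-butyldimethylsilyloxy)longipin-2-en-1-one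
Conditions: LDA, THF, −78 °C; DMPU, −78 °C to rt
Reagents that add atoms: none
Why: Kinetic α′-deprotonation of the β-methyl enone at C11 (as with isophorone) is followed by intramolecular SN2 enolate alkylation (4-exo-tet), the classical closure of pinane-, copaane- and longipinane-type cyclobutanes, in which the pseudo-axial C5 lies over C11, the outward mesylate leaves with inversion at C5, and the C11 configuration is dictated by the bridge.

Step 15
Reactants: 19 (4R,5S,7R,9R,10R,11R)-7,9-bis(tert-butyldimethylsilyloxy)longipin-2-en-1-one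
Product: 20 (4R,5S,7R,9R,10R,11R)-7,9-dihydroxylongipin-2-en-1-one
Conditions: HF·pyridine, THF, rt to 40 °C
Reagents that add atoms: none
Why: Fluoride-mediated desilylation frees both alcohols, and the bridgehead positions of the cage cannot enolise, so no stereocentre is at risk.

Step 16
Reactants: 20 (4R,5S,7R,9R,10R,11R)-7,9-dihydroxylongipin-2-en-1-one; 21 3-methylbut-2-enoyl chloride
Product: 22 (4R,5S,7R,9R,10R,11R)-7-hydroxy-9-(3-methylbut-2-enoyloxy)longipin-2-en-1-one
Conditions: 21 (1.0 equiv), pyridine, DMAP (cat.), CH2Cl2, −20 °C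
Reagents that add atoms: none
Why: DMAP-catalysed acylation with one equivalent of acid chloride should go first to the C9 hydroxyl, whose quaternary neighbour C10 is tied back in the cyclobutane and bears one methyl group, rather than to the C7 hydroxyl beside the gem-dimethyl C6.

Step 17
Reactants: 22 (4R,5S,7R,9R,10R,11R)-7-hydroxy-9-(3-methylbut-2-enoyloxy)longipin-2-en-1-one; 23 (E)-2-methylbut-2-enoyl chloride
Product: 24 (4R,5S,7R,9R,10R,11R)-7-[(E)-2-methylbut-2-enoyloxy]-9-(3-methylbut-2-enoyloxy)longipin-2-en-1-one (target)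
Conditions: 23, pyridine, DMAP, toluene, 60 °C
Reagents that add atoms: none
Why: Forcing DMAP-catalysed acylation esterifies the remaining neopentyl C7 alcohol with retention, and the tiglate is the stable E isomer, so its geometry holds.

Compound list
1 | (R)-4-(tert-butyldimethylsilyloxy)cyclopent-2-en-1-one | O=C1C[C@@H](O[Si](C)(C)C(C)(C)C)C=C1 | starting material
2 | lithium (3R,4R)-3-allyl-4-(tert-butyldimethylsilyloxy)cyclopent-1-en-1-olate (allyl trans to OTBS) | [Li+].[O-]C1=C[C@@H](CC=C)[C@H](O[Si](C)(C)C(C)(C)C)C1 | intermediate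
3 | (R)-3-allyl-4-(tert-butyldimethylsilyloxy)cyclopent-2-en-1-one | O=C1C[C@@H](O[Si](C)(C)C(C)(C)C)C(CC=C)=C1 | intermediate
4 | (3S,4R)-3-allyl-4-(tert-butyldimethylsilyloxy)-3-methyl-1-(trimethylsilyloxy)cyclopent-1-ene (methyl trans, allyl cis to OTBS) | C[Si](C)(C)OC1=C[C@](C)(CC=C)[C@H](O[Si](C)(C)C(C)(C)C)C1 | intermediate
5 | isobutyryl chloride | CC(C)C(=O)Cl | starting material
6 | dimethylketene | CC(C)=C=O | intermediate
7 | 4-allyl-3-(tert-butyldimethylsilyloxy)-4,7,7-trimethyl-1-(trimethylsilyloxy)bicyclo[3.2.0]heptan-6-one (cis-fused; cyclobutanone on the face opposite to allyl and OTBS) | O=C1[C@H]2[C@](C)(CC=C)[C@H](O[Si](C)(C)C(C)(C)C)C[C@@]2(O[Si](C)(C)C)C1(C)C | intermediate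
8 | (5S,6R)-5-allyl-6-hydroxy-2,2,5-trimethylcycloheptane-1,3-dione | O=C1C[C@@H](O)[C@@](C)(CC=C)CC(=O)C1(C)C | intermediate
9 | (3R,5R,6S)-6-allyl-3,5-dihydroxy-2,2,6-trimethylcycloheptan-1-one | O[C@@H]1C[C@@H](O)[C@@](C)(CC=C)CC(=O)C1(C)C | intermediate
10 | (3R,5R,6S)-6-allyl-3,5-bis(tert-butyldimethylsilyloxy)-2,2,6-trimethylcycloheptan-1-one | CC(C)(C)[Si](C)(C)O[C@@H]1C[C@@H](O[Si](C)(C)C(C)(C)C)[C@@](C)(CC=C)CC(=O)C1(C)C | intermediate
11 | 2-[(1S,2R,4R)-2,4-bis(tert-butyldimethylsilyloxy)-1,5,5-trimethyl-6-oxocycloheptyl]acetaldehyde | CC(C)(C)[Si](C)(C)O[C@@H]1C[C@@H](O[Si](C)(C)C(C)(C)C)[C@@](C)(CC=O)CC(=O)C1(C)C | intermediate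
12 | (3R,5R,6S)-3,5-bis(tert-butyldimethylsilyloxy)-6-(2-hydroxypent-3-ynyl)-2,2,6-trimethylcycloheptan-1-one (carbinol epimers) | CC(C)(C)[Si](C)(C)O[C@@H]1C[C@@H](O[Si](C)(C)C(C)(C)C)[C@@](C)(CC(O)C#CC)CC(=O)C1(C)C | intermediate
13 | (3R,5R,6S)-3,5-bis(tert-butyldimethylsilyloxy)-2,2,6-trimethyl-6-(2-oxopent-3-ynyl)cycloheptan-1-one | CC(C)(C)[Si](C)(C)O[C@@H]1C[C@@H](O[Si](C)(C)C(C)(C)C)[C@@](C)(CC(=O)C#CC)CC(=O)C1(C)C | intermediate
14 | 7,9-bis(tert-butyldimethylsilyloxy)-5,11-secolongipin-2-ene-1,5-dione (cis-fused, C4–H cis to C10–CH3) | CC(C)(C)[Si](C)(C)O[C@@H]1C[C@@H](O[Si](C)(C)C(C)(C)C)[C@@]2(C)CC(=O)C=C(C)[C@H]2C(=O)C1(C)C | intermediate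
15 | 7,9-bis(tert-butyldimethylsilyloxy)-1-hydroxy-5,11-secolongipin-2-en-5-one (C1 epimers) | CC(C)(C)[Si](C)(C)O[C@@H]1C[C@@H](O[Si](C)(C)C(C)(C)C)[C@@]2(C)CC(O)C=C(C)[C@H]2C(=O)C1(C)C | intermediate
16 | (5S)-7,9-bis(tert-butyldimethylsilyloxy)-5,11-secolongipin-2-ene-1,5-diol (C1 epimers) | CC(C)(C)[Si](C)(C)O[C@@H]1C[C@@H](O[Si](C)(C)C(C)(C)C)[C@@]2(C)CC(O)C=C(C)[C@H]2[C@H](O)C1(C)C | intermediate
17 | (5S)-7,9-bis(tert-butyldimethylsilyloxy)-5-hydroxy-5,11-secolongipin-2-en-1-one | CC(C)(C)[Si](C)(C)O[C@@H]1C[C@@H](O[Si](C)(C)C(C)(C)C)[C@@]2(C)CC(=O)C=C(C)[C@H]2[C@H](O)C1(C)C | intermediate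
18 | (5S)-7,9-bis(tert-butyldimethylsilyloxy)-5-(methanesulfonyloxy)-5,11-secolongipin-2-en-1-one | CC(C)(C)[Si](C)(C)O[C@@H]1C[C@@H](O[Si](C)(C)C(C)(C)C)[C@@]2(C)CC(=O)C=C(C)[C@H]2[C@H](OS(C)(=O)=O)C1(C)C | intermediate
19 | (4R,5S,7R,9R,10R,11R)-7,9-bis(tert-butyldimethylsilyloxy)longipin-2-en-1-one | CC(C)(C)[Si](C)(C)O[C@@H]1C[C@@H](O[Si](C)(C)C(C)(C)C)[C@@]2(C)[C@@H]3C(=O)C=C(C)[C@H]2[C@@H]3C1(C)C | intermediate
20 | (4R,5S,7R,9R,10R,11R)-7,9-dihydroxylongipin-2-en-1-one | O[C@@H]1C[C@@H](O)[C@@]2(C)[C@@H]3C(=O)C=C(C)[C@H]2[C@@H]3C1(C)C | intermediate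
21 | 3-methylbut-2-enoyl chloride (senecioyl chloride) | CC(C)=CC(=O)Cl | starting material
22 | (4R,5S,7R,9R,10R,11R)-7-hydroxy-9-(3-methylbut-2-enoyloxy)longipin-2-en-1-one | O[C@@H]1C[C@@H](OC(=O)C=C(C)C)[C@@]2(C)[C@@H]3C(=O)C=C(C)[C@H]2[C@@H]3C1(C)C | intermediate
23 | (E)-2-methylbut-2-enoyl chloride (tigloyl chloride) | C/C=C(\C)C(=O)Cl | starting material
24 | (4R,5S,7R,9R,10R,11R)-7-[(E)-2-methylbut-2-enoyloxy]-9-(3-methylbut-2-enoyloxy)longipin-2-en-1-one | C/C=C(\C)C(=O)O[C@@H]1C[C@@H](OC(=O)C=C(C)C)[C@@]2(C)[C@@H]3C(=O)C=C(C)[C@H]2[C@@H]3C1(C)C | target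

Total step count: 17. Longest linear sequence: 17.

Steps most likely to fail

Step 14. Proton transfer may turn the kinetic C11 enolate into the extended C4 dienolate, which would expel the mesylate by vinylogous E1cB elimination. Displacement at the neopentyl C5 may also be too slow to compete. The fallback removes the acidity of C4–H by masking the alkene. It sets out from 17. Weitz–Scheffer epoxidation (H2O2, NaOH, MeOH, as for isophorone) gives the 2,3-epoxy ketone F1, and either epoxide isomer serves. Mesylation gives the epoxy mesylate F2, in which C11 is the only enolisable position. LDA then closes the cyclobutane to the caged epoxy ketone F3. SmI2 (THF–MeOH, −78 °C) opens the epoxide reductively to the 3-hydroxy ketone F4. Dehydration with the Burgess reagent towards the acidic C2–H brings the route back at 19.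

Step 11. Protonation of the reduced C5 centre may show poor facial selectivity or place the oxygen over the six-membered ring, from where the mesylate cannot leave anti to C11. The fallback makes use of that epimer and sets out from 15. NaBH4 in MeOH at rt (steric approach control, hydride from the open side) gives the 5-epi diol F5. MnO2 then gives the 5-epi hydroxy enone F6. Garegg–Samuelsson iodination (PPh3, I2, imidazole, toluene, heat) replaces the inward hydroxyl with inversion and gives the outward iodide F7. The conditions of step 14 cyclise F7 to 19.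

Step 3. Dimerisation of dimethylketene may outrun its addition to an enol ether whose C4 is neopentyl. The reaction may also stop after C-acylation and silyl transfer, without the second bond. The fallback keeps the same two bond formations but uses the far more reactive dichloroketene and adds the methyl groups later. It sets out from 4. Dichloroacetyl chloride and Et3N in hexane give the dichlorocyclobutanone F8. Zn in AcOH, then warming in aqueous i-PrOH–AcOH, dechlorinates and ring-enlarges it to the cycloheptane-1,3-dione F9. Double C-methylation of the acidic C6 position (MeI, K2CO3, acetone) gives the 2,2-dimethyl dione F10. Aqueous HF in MeCN removes the C9 silyl group and returns to the route at 8.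

Further compounds
F1 | step 14 | (5S)-7,9-bis(tert-butyldimethylsilyloxy)-2,3-epoxy-5-hydroxy-5,11-secolongipinan-1-one | CC(C)(C)[Si](C)(C)O[C@@H]1C[C@@H](O[Si](C)(C)C(C)(C)C)[C@@]2(C)CC(=O)C3OC3(C)[C@H]2[C@H](O)C1(C)C
F2 | step 14 | (5S)-5-mesylate of F1 | CC(C)(C)[Si](C)(C)O[C@@H]1C[C@@H](O[Si](C)(C)C(C)(C)C)[C@@]2(C)CC(=O)C3OC3(C)[C@H]2[C@H](OS(C)(=O)=O)C1(C)C
F3 | step 14 | 7,9-bis(tert-butyldimethylsilyloxy)-2,3-epoxylongipinan-1-one | CC(C)(C)[Si](C)(C)O[C@@H]1C[C@@H](O[Si](C)(C)C(C)(C)C)[C@@]2(C)[C@@H]3C(=O)C4OC4(C)[C@H]2[C@@H]3C1(C)C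
F4 | step 14 | 7,9-bis(tert-butyldimethylsilyloxy)-3-hydroxylongipinan-1-one | CC(C)(C)[Si](C)(C)O[C@@H]1C[C@@H](O[Si](C)(C)C(C)(C)C)[C@@]2(C)[C@@H]3C(=O)CC(C)(O)[C@H]2[C@@H]3C1(C)C
F5 | step 11 | (5R)-7,9-bis(tert-butyldimethylsilyloxy)-5,11-secolongipin-2-ene-1,5-diol (C1 epimers) | CC(C)(C)[Si](C)(C)O[C@@H]1C[C@@H](O[Si](C)(C)C(C)(C)C)[C@@]2(C)CC(O)C=C(C)[C@H]2[C@@H](O)C1(C)C
F6 | step 11 | (5R)-7,9-bis(tert-butyldimethylsilyloxy)-5-hydroxy-5,11-secolongipin-2-en-1-one | CC(C)(C)[Si](C)(C)O[C@@H]1C[C@@H](O[Si](C)(C)C(C)(C)C)[C@@]2(C)CC(=O)C=C(C)[C@H]2[C@@H](O)C1(C)C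
F7 | step 11 | 7,9-bis(tert-butyldimethylsilyloxy)-5-iodo-5,11-secolongipin-2-en-1-one (iodine on the outer side of C5) | CC(C)(C)[Si](C)(C)O[C@@H]1C[C@@H](O[Si](C)(C)C(C)(C)C)[C@@]2(C)CC(=O)C=C(C)[C@H]2[C@H](I)C1(C)C
F8 | step 3 | 4-allyl-3-(tert-butyldimethylsilyloxy)-7,7-dichloro-4-methyl-1-(trimethylsilyloxy)bicyclo[3.2.0]heptan-6-one | O=C1[C@H]2[C@](C)(CC=C)[C@H](O[Si](C)(C)C(C)(C)C)C[C@@]2(O[Si](C)(C)C)C1(Cl)Cl
F9 | step 3 | (5S,6R)-5-allyl-6-(tert-butyldimethylsilyloxy)-5-methylcycloheptane-1,3-dione | O=C1C[C@@H](O[Si](C)(C)C(C)(C)C)[C@@](C)(CC=C)CC(=O)C1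
F10 | step 3 | (5S,6R)-5-allyl-6-(tert-butyldimethylsilyloxy)-2,2,5-trimethylcycloheptane-1,3-dione | O=C1C[C@@H](O[Si](C)(C)C(C)(C)C)[C@@](C)(CC=C)CC(=O)C1(C)C
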